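**Strategy.** The plan rests on cutting the C5–C6 bond of both pyrone rings B and C. C6 (ethyl-bearing) comes from a propionyl unit. C5 (methyl-bearing) is the γ-carbon of a 3-oxopentanoate whose α-carbon (future C3) is already tied through a CH2 bridge to benzene ring A. One two-directional γ-acylation of the twin keto ester polyanion with N-methoxy-N-methylpropanamide installs both bonds and every remaining pyrone carbon at once. The precursor is 2,4,6-trimethoxyisobutyrophenone carrying a CH2–CH(CO2Me)–CO–Et arm at C3 and at C5, assembled by acylation, double bromomethylation and double enolate alkylation. Double lactonisation and global O-demethylation finish the synthesis.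

Key step: step 4

Remark on the chemistry: the target has no stereocentre, so 9 and 13 are carried as mixtures of epimers and keto–enol tautomers; one extra equivalent of LiN(iPr)2 is budgeted in step 4 because the isobutyryl CH is expected to be enolised, which masks that ketone in the flask as an inert lithium enolate that returns on quench.

Step 1
Reactants: 1 1,3,5-trimethoxybenzene; 2 isobutyryl chloride
Product: 3 2-methyl-1-(2,4,6-trimethoxyphenyl)propan-1-one
Conditions: AlCl3 (1.1 equiv), CH2Cl2, 0 °C, short contact; ice-water
Reagents that add atoms: none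
Why: Friedel–Crafts acylation of the symmetric, strongly activated arene can give only one regioisomer, stops after one acylation because the AlCl3-bound ketone deactivates the ring, and at 0 °C the ortho-methoxy groups should escape Lewis acid demethylation.

Step 2
Reactants: 3 2-methyl-1-(2,4,6-trimethoxyphenyl)propan-1-one; 4 paraformaldehyde (3 equiv)
Product: 6 1-[3,5-bis(bromomethyl)-2,4,6-trimethoxyphenyl]-2-methylpropan-1-one, via mono(bromomethyl) ketone 5 (not isolated)
Conditions: 33% HBr in AcOH, rt → 45 °C; poured on ice, used without chromatography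
Reagents that add atoms: hydrogen bromide, Br
Why: Blanc-type bromomethylation, in which protonated formaldehyde attacks the two remaining ring positions (each flanked by two methoxy groups) and HBr turns the benzylic alcohols into bromides; the acyl group is twisted out of conjugation and deactivates the ring only weakly, and excess formaldehyde and HBr should let the second substitution outrun benzylation of 5 by benzylic cations.

Step 3
Reactants: 6 1-[3,5-bis(bromomethyl)-2,4,6-trimethoxyphenyl]-2-methylpropan-1-one; 7 methyl 3-oxopentanoate (5 equiv)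
Product: 9 dimethyl 2,2'-[(5-isobutyryl-2,4,6-trimethoxy-1,3-phenylene)bis(methylene)]bis(3-oxopentanoate) as an epimer mixture, via sodium enolate 8 (not isolated)
Conditions: 7, NaH (4.8 equiv), THF, 0 °C; then 6, 0 °C → rt; aq NH4Cl; excess 7 removed under high vacuum
Reagents that add atoms: none
Why: Acetoacetic-ester-type C-alkylation (SN2) of the stabilised sodium enolate by the activated benzylic bromides; the excess of 7 keeps the enolate charge on the more acidic unsubstituted keto ester, which suppresses a second alkylation of an attached arm, and one keto ester cannot bridge the two meta-disposed CH2 groups of the same ring.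

Step 4
Reactants: 9 dimethyl 2,2'-[(5-isobutyryl-2,4,6-trimethoxy-1,3-phenylene)bis(methylene)]bis(3-oxopentanoate); 10 N-methoxy-N-methylpropanamide (3.5 equiv)
Product: 13 dimethyl 2,2'-[(5-isobutyryl-2,4,6-trimethoxy-1,3-phenylene)bis(methylene)]bis(4-methyl-3,5-dioxoheptanoate) as an epimer mixture, via pentaanion 11 (not isolated), via tetrahedral bis-adduct 12 (not isolated)
Conditions: NaH (2.1 equiv), THF, 0 °C → rt; LiN(iPr)2 (commercial solution, 3.3 equiv), −78 → 0 °C; 10, −78 → −40 °C; poured into cold 1 M HCl
Reagents that add atoms: none
Why: NaH first turns both β-keto ester arms into sodium enolates, which shields every ester and arm ketone, and LiN(iPr)2 then removes one γ-proton from each propionyl CH2 and enolises the isobutyryl CH, giving pentaanion 11 whose two γ-carbanions are by far its most nucleophilic sites. Each carbanion adds to the carbonyl of 10, and the resulting N-methoxy-N-methyl hemiaminal is held as a lithium chelate (12) until the acid quench, so each arm takes up one propionyl group only and the new diketone is never exposed to carbanions. The closest known reaction type is the γ-acylation of α-substituted β-keto ester dianions with N-methoxy-N-methylamides or esters, a Claisen-type condensation run here in two directions with Weinreb-type control of mono-addition. No ring is closed in this step. The new C4 stereocentres (like those at C2) are enolisable and become sp2 ring carbons in step 5, so they need no control. The step needs γ- over α-selectivity and no acylation at the isobutyryl group: the α-positions are blocked as stabilised enolates, and the isobutyryl enolate is tetrasubstituted, flanked by two ortho-methoxy groups and unreactive toward an amide at −78 °C, so it simply returns the ketone on protonation.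

Step 5
Reactants: 13 dimethyl 2,2'-[(5-isobutyryl-2,4,6-trimethoxy-1,3-phenylene)bis(methylene)]bis(4-methyl-3,5-dioxoheptanoate)
Product: 14 3,3'-{[5-(2-methylpropanoyl)-2,4,6-trimethoxy-1,3-phenylene]bis(methylene)}bis(6-ethyl-4-hydroxy-5-methyl-2H-pyran-2-one)
Conditions: DBU (4 equiv), toluene, 90 °C; 1 M HCl work-up
Reagents that add atoms: none
Why: Base-induced double lactonisation known for 3,5-diketo esters, in which DBU forms the enolate of each C5 ketone and its oxygen attacks the methyl ester (6-exo-trig acyl substitution) with loss of methanol; the resulting 4-hydroxy-2-pyrone anion is a stabilised vinylogous carboxylate that drives the closure and erases the C2 and C4 stereocentres, while the hindered isobutyryl ketone and the aryl ethers are inert.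

Step 6
Reactants: 14 3,3'-{[5-(2-methylpropanoyl)-2,4,6-trimethoxy-1,3-phenylene]bis(methylene)}bis(6-ethyl-4-hydroxy-5-methyl-2H-pyran-2-one)
Product: 15 3,3'-{[2,4,6-trihydroxy-5-(2-methylpropanoyl)-1,3-phenylene]bis(methylene)}bis(6-ethyl-4-hydroxy-5-methyl-2H-pyran-2-one)
Conditions: BBr3 (10 equiv), CH2Cl2, −78 °C → rt; ice-water
Reagents that add atoms: none
Why: BBr3 ether cleavage, in which boron binds each methoxy oxygen and bromide removes the methyl group by SN2; the two ethers ortho to the ketone are helped by chelation, the central one is twisted out of the ring plane and therefore basic, and the 4-hydroxy-2-pyrones only form boron enolates that hydrolyse back on work-up, the low temperature sparing the CH2 bridges.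

**Compound list**

1 | 1,3,5-trimethoxybenzene | COc1cc(OC)cc(OC)c1 | starting material
2 | isobutyryl chloride (2-methylpropanoyl chloride) | CC(C)C(=O)Cl | starting material
3 | 2-methyl-1-(2,4,6-trimethoxyphenyl)propan-1-one | CC(C)C(=O)c1c(OC)cc(OC)cc1OC | intermediate
4 | paraformaldehyde (formaldehyde source, monomer unit given) | C=O | starting material
5 | 1-[3-(bromomethyl)-2,4,6-trimethoxyphenyl]-2-methylpropan-1-one | CC(C)C(=O)c1c(OC)cc(OC)c(CBr)c1OC | intermediate (not isolated)
6 | 1-[3,5-bis(bromomethyl)-2,4,6-trimethoxyphenyl]-2-methylpropan-1-one | CC(C)C(=O)c1c(OC)c(CBr)c(OC)c(CBr)c1OC | intermediate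
7 | methyl 3-oxopentanoate | CCC(=O)CC(=O)OC | starting material
8 | sodium enolate of methyl 3-oxopentanoate (geometry not defined) | CCC([O-])=CC(=O)OC.[Na+] | intermediate (not isolated)
9 | dimethyl 2,2'-[(5-isobutyryl-2,4,6-trimethoxy-1,3-phenylene)bis(methylene)]bis(3-oxopentanoate), epimer mixture | CC(C)C(=O)c1c(OC)c(CC(C(=O)OC)C(=O)CC)c(OC)c(CC(C(=O)OC)C(=O)CC)c1OC | intermediate
10 | N-methoxy-N-methylpropanamide | CCC(=O)N(C)OC | starting material
11 | pentaanion of 9: two arm enolate/γ-carbanion dianions plus the isobutyryl enolate, disodium trilithium salt | CC(C)=C([O-])c1c(OC)c(CC(C(=O)OC)=C([O-])[CH-]C)c(OC)c(CC(C(=O)OC)=C([O-])[CH-]C)c1OC.[Na+].[Na+].[Li+].[Li+].[Li+] | intermediate (not isolated)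
12 | tetrahedral bis-adduct: both γ-carbons bonded to a C(O−)(Et)N(Me)OMe carbon, arm enolates and isobutyryl enolate retained, diastereomer mixture | CC(C)=C([O-])c1c(OC)c(CC(C(=O)OC)=C([O-])C(C)C([O-])(CC)N(C)OC)c(OC)c(CC(C(=O)OC)=C([O-])C(C)C([O-])(CC)N(C)OC)c1OC.[Na+].[Na+].[Li+].[Li+].[Li+] | intermediate (not isolated)
13 | dimethyl 2,2'-[(5-isobutyryl-2,4,6-trimethoxy-1,3-phenylene)bis(methylene)]bis(4-methyl-3,5-dioxoheptanoate), epimer mixture | CC(C)C(=O)c1c(OC)c(CC(C(=O)OC)C(=O)C(C)C(=O)CC)c(OC)c(CC(C(=O)OC)C(=O)C(C)C(=O)CC)c1OC | intermediate
14 | 3,3'-{[5-(2-methylpropanoyl)-2,4,6-trimethoxy-1,3-phenylene]bis(methylene)}bis(6-ethyl-4-hydroxy-5-methyl-2H-pyran-2-one) | CCc1oc(=O)c(Cc2c(OC)c(Cc3c(O)c(C)c(CC)oc3=O)c(OC)c(C(=O)C(C)C)c2OC)c(O)c1C | intermediate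
15 | 3,3'-{[2,4,6-trihydroxy-5-(2-methylpropanoyl)-1,3-phenylene]bis(methylene)}bis(6-ethyl-4-hydroxy-5-methyl-2H-pyran-2-one) | CCc1oc(=O)c(Cc2c(O)c(Cc3c(O)c(C)c(CC)oc3=O)c(O)c(C(=O)C(C)C)c2O)c(O)c1C | target

**Total step count:** 6
**Longest linear sequence:** 6 steps (1 → 3 → 6 → 9 → 13 → 14 → 15)

**Steps most likely to fail**

1. Step 4. The secondary γ-carbanions sit next to a crowded enolate and may add to the amide too slowly. Proton transfer from the amide α-CH2 could then quench them, returning one or both arms unacylated. The fallback sets out from 9 and comes back to the route at 13. Pentaanion 11 is generated as in step 4 and trapped at −78 °C with propanal (2.0 equiv) instead of the amide. This aldol addition is fast even for hindered carbanions and should outpace reaction at the isobutyryl enolate. It should give dimethyl 2,2'-[(5-isobutyryl-2,4,6-trimethoxy-1,3-phenylene)bis(methylene)]bis(5-hydroxy-4-methyl-3-oxoheptanoate) F1 as a diastereomer mixture. Oxidation of both secondary alcohols with Dess–Martin periodinane (CH2Cl2, NaHCO3, rt) should then deliver 13 for step 5.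

2. Step 2. After the first bromomethylation the ring is still electron-rich and may capture benzylic cations, leading to diarylmethane oligomers. HBr may also cleave a methoxy group next to the carbonyl. The fallback sets out from 3 and comes back at 6. Double Rieche formylation (Cl2CHOMe, TiCl4, CH2Cl2, 0 °C → rt) should give 5-(2-methylpropanoyl)-2,4,6-trimethoxybenzene-1,3-dicarbaldehyde F2. NaBH4 (MeOH/THF, 0 °C) should reduce only the aldehydes, since the ketone is shielded by two ortho-methoxy groups, giving 1-[3,5-bis(hydroxymethyl)-2,4,6-trimethoxyphenyl]-2-methylpropan-1-one F3. PBr3 (Et2O, 0 °C) then converts the diol into 6.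

3. Step 6. The Lewis acid may cut or scramble the CH2 bridges by a retro-Friedel–Crafts-type loss of a pyrone-methylene unit from the very electron-rich ring A. Cleavage of the doubly flanked central ether may also stall. The fallback avoids late deprotection by a convergent, unprotected union; it sets out from 3, 7 and 10 and comes back at 15.
   - Ring A: 3 is demethylated at this simple, bridge-free stage (BBr3, CH2Cl2) to 2-methyl-1-(2,4,6-trihydroxyphenyl)propan-1-one F4.
   - Pyrone: 7 is γ-acylated with 10 under the conditions of step 4 (single arm, no aryl ketone) to methyl 4-methyl-3,5-dioxoheptanoate F5. DBU in hot toluene lactonises it to 6-ethyl-4-hydroxy-5-methyl-2H-pyran-2-one F6.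
   - Union: N,N-dimethylmethyleneiminium iodide (Eschenmoser's salt) aminomethylates C3 of the pyrone to the Mannich base 3-[(dimethylamino)methyl]-6-ethyl-4-hydroxy-5-methyl-2H-pyran-2-one F7. Two equivalents of F7 are warmed with F4. Loss of dimethylamine gives a 3-methylene-pyran-2,4-dione, which the two free ring carbons of F4 capture in a Mannich-type, Friedel–Crafts-like conjugate addition, giving 15.

**Further compounds**

F1 | step 4 | dimethyl 2,2'-[(5-isobutyryl-2,4,6-trimethoxy-1,3-phenylene)bis(methylene)]bis(5-hydroxy-4-methyl-3-oxoheptanoate), diastereomer mixture | CC(C)C(=O)c1c(OC)c(CC(C(=O)OC)C(=O)C(C)C(O)CC)c(OC)c(CC(C(=O)OC)C(=O)C(C)C(O)CC)c1OC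
F2 | step 2 | 5-(2-methylpropanoyl)-2,4,6-trimethoxybenzene-1,3-dicarbaldehyde | CC(C)C(=O)c1c(OC)c(C=O)c(OC)c(C=O)c1OC
F3 | step 2 | 1-[3,5-bis(hydroxymethyl)-2,4,6-trimethoxyphenyl]-2-methylpropan-1-one | CC(C)C(=O)c1c(OC)c(CO)c(OC)c(CO)c1OC
F4 | step 6 | 2-methyl-1-(2,4,6-trihydroxyphenyl)propan-1-one | CC(C)C(=O)c1c(O)cc(O)cc1O
F5 | step 6 | methyl 4-methyl-3,5-dioxoheptanoate | CCC(=O)C(C)C(=O)CC(=O)OC
F6 | step 6 | 6-ethyl-4-hydroxy-5-methyl-2H-pyran-2-one | CCc1oc(=O)cc(O)c1C
F7 | step 6 | 3-[(dimethylamino)methyl]-6-ethyl-4-hydroxy-5-methyl-2H-pyran-2-one | CCc1oc(=O)c(CN(C)C)c(O)c1C
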